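**Strategy.** The route rests on disconnecting the bond between the 4-hydroxyphenyl-bearing methine C-c and C5 of the dihydrobenzofuran benzene ring, i.e. the cyclopentane made of C-c, the two ring-fusion methines and benzofuran C5/C6. A tertiary 1-(4-benzyloxybenzyl)indan-1-ol, assembled by α-arylation of an enantioenriched 3-arylindanone with an enantioenriched dihydrobenzofuranyl bromide, is ionised with TFAA/TFA. Dehydration, face-selective reprotonation and Friedel–Crafts closure funnel all carbinol and alkene isomers into the cis-fused diquinane with exo aryl, setting two stereocentres. The step exploits the para-alkoxybenzylic C-c and the arene carbon para to the dihydrofuran oxygen; transient O-trifluoroacetylation of the neighbouring phenol directs closure there.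

Key step: step 11

Remark (labels): C-a = ArCH next to the resorcinol ring (indanone C3); C-b = indanone C1; C-c = the second ArCH; C-d = indanone C2; benzofuran ring numbered O1, C2, C3, C3a, C4–C7, C7a.
Remark (assumption): the sense of induction of the chiral Pd ligand (step 3) and the chiral Rh catalyst (step 7) is not predicted here; the antipode that gives the drawn configuration is assumed to be chosen after a test reaction.

Step 1
Reactants: 1 1-[3,5-bis(benzyloxy)phenyl]ethanone
Product: 2 1-[3,5-bis(benzyloxy)-2-bromophenyl]ethanone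
Conditions: NBS (1.05 equiv), MeCN, 0 °C → rt
Reagents that add atoms: N-bromosuccinimide, O=C1CCC(=O)N1Br
Why: Electrophilic aromatic bromination; the position ortho to the acetyl group is ortho/para to both benzyloxy groups and should be brominated in preference to the hindered position between them.

Step 2
Reactants: 2 1-[3,5-bis(benzyloxy)-2-bromophenyl]ethanone; 3 4-(benzyloxy)benzaldehyde
Product: 4 (E)-1-[3,5-bis(benzyloxy)-2-bromophenyl]-3-[4-(benzyloxy)phenyl]prop-2-en-1-one
Conditions: KOH, EtOH/THF, rt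
Reagents that add atoms: none
Why: Claisen–Schmidt aldol condensation of the methyl ketone with the non-enolisable aldehyde should give the E-enone.

Step 3
Reactants: 4 (E)-1-[3,5-bis(benzyloxy)-2-bromophenyl]-3-[4-(benzyloxy)phenyl]prop-2-en-1-one
Product: 5 (R)-4,6-bis(benzyloxy)-3-[4-(benzyloxy)phenyl]indan-1-one
Conditions: Pd(OAc)2 (5 mol %), (R)- or (S)-3,5-Xyl-MeO-BIPHEP (6 mol %, antipode giving (R)-5), i-Pr2NEt (3 equiv), DMF, 90 °C
Reagents that add atoms: none
Why: Pd-catalysed asymmetric reductive Heck cyclisation (intramolecular conjugate arylation); the chiral bisphosphine controls the enantio-determining insertion of the enone into the aryl–Pd bond and so sets C-a, the Pd enolate is protonated and the amine returns Pd(0).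

Step 4
Reactants: 6 1,3-bis(benzyloxy)-5-bromobenzene; 7 4-bromo-2,6-difluorobenzoyl chloride
Product: 9 [3,5-bis(benzyloxy)phenyl](4-bromo-2,6-difluorophenyl)methanone, via arylmagnesium bromide 8 (not isolated)
Conditions: Mg, THF, 50 °C; then 7, CuI (10 mol %), THF, −40 °C
Reagents that add atoms: none
Why: Grignard formation followed by copper-catalysed acylation with the aroyl chloride at low temperature should stop at the diaryl ketone, which is shielded by the two ortho fluorines.

Step 5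
Reactants: 9 [3,5-bis(benzyloxy)phenyl](4-bromo-2,6-difluorophenyl)methanone; 10 [4-(benzyloxy)phenyl]methanol
Product: 11 [3,5-bis(benzyloxy)phenyl](4-bromo-2,6-bis{[4-(benzyloxy)benzyl]oxy}phenyl)methanone
Conditions: 10 (2.3 equiv), NaH (2.5 equiv), DMF, 0 → 60 °C
Reagents that add atoms: none
Why: Twofold SNAr; both fluorines are ortho to the ketone and are displaced by the benzylic alkoxide, whereas the bromide para to the carbonyl is a far poorer leaving group.

Step 6
Reactants: 11 [3,5-bis(benzyloxy)phenyl](4-bromo-2,6-bis{[4-(benzyloxy)benzyl]oxy}phenyl)methanone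
Product: 12 hydrazone of ketone 11
Conditions: N2H4·H2O (20 equiv), AcOH (cat.), n-BuOH, 110 °C (sealed)
Reagents that add atoms: hydrazine (as hydrate), NN
Why: Hydrazone condensation, driven by excess hydrazine and heat because the carbonyl is flanked by two ortho alkoxy groups.

Step 7
Reactants: 12 hydrazone of ketone 11
Product: 14 (2R,3S)-cis-2-[4-(benzyloxy)phenyl]-3-[3,5-bis(benzyloxy)phenyl]-4-{[4-(benzyloxy)benzyl]oxy}-6-bromo-2,3-dihydrobenzofuran, via diaryldiazomethane 13 (not isolated)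
Conditions: MnO2 (8 equiv), CH2Cl2, 0 °C → rt; filter; Rh2(S-PTAD)4 or its antipode (1 mol %, the one giving 3S), CH2Cl2, 0 °C → rt
Reagents that add atoms: none
Why: Oxidation to the diazo compound and Rh(II)-catalysed intramolecular 1,5 C–H insertion of the donor/donor carbene into an ArCH2–O bond (the two ether arms are equivalent); the chiral catalyst sets C3 and the concerted insertion should give the 2,3-cis ring, whose C2 is corrected in step 9.

Step 8
Reactants: 5 (R)-4,6-bis(benzyloxy)-3-[4-(benzyloxy)phenyl]indan-1-one; 14 (2R,3S)-cis-dihydrobenzofuranyl bromide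
Product: 15 (2R,3R)-trans-4,6-bis(benzyloxy)-3-[4-(benzyloxy)phenyl]-2-[(2R,3S)-cis-dihydrobenzofuran-6-yl]indan-1-one (dihydrobenzofuran substituents as in 14)
Conditions: Pd(OAc)2 (5 mol %), P(t-Bu)3·HBF4 (10 mol %), NaOt-Bu (2.2 equiv), toluene, 60 °C
Reagents that add atoms: none
Why: Pd-catalysed ketone α-arylation; the enolisable C-d should settle trans to the C-a aryl group under the basic conditions (steric and thermodynamic control), and C-a is not touched.

Step 9
Reactants: 15 trans-2,3-diarylindanone with cis-dihydrobenzofuran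
Product: 17 (2R,3R)-trans-4,6-bis(benzyloxy)-3-[4-(benzyloxy)phenyl]-2-{(2S,3S)-2-[4-(benzyloxy)phenyl]-3-[3,5-bis(benzyloxy)phenyl]-4-hydroxy-2,3-dihydrobenzofuran-6-yl}indan-1-one, via cis-dihydrobenzofuran phenol 16 (not isolated)
Conditions: CF3CO2H (20 vol %), C6HMe5 (5 equiv), CH2Cl2, 0 °C → rt
Reagents that add atoms: none
Why: Acidolysis of the para-alkoxybenzyl aryl ether (cation trapped by pentamethylbenzene) and acid-mediated epimerisation of benzofuran C2 through reversible ionisation of the para-alkoxybenzylic C–O bond to the more stable 2,3-trans ring; C3 is untouched and the benzofuran benzene ring is still symmetric, so reclosure on either oxygen gives the same compound.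

Step 10
Reactants: 17 phenol ketone; 18 1-(benzyloxy)-4-(chloromethyl)benzene
Product: 20 (2R,3R)-1-[4-(benzyloxy)benzyl]indan-1-ol derived from 17 (both C-b epimers), via benzylic Grignard reagent 19 (not isolated)
Conditions: 18, Mg, THF, 0 °C; CeCl3 (4 equiv), THF, −78 °C; then 17, −78 → 0 °C; aq NH4Cl
Reagents that add atoms: none
Why: 1,2-Addition of a benzylic organocerium reagent, which should suppress enolisation of the acidic 2-aryl ketone; the new carbinol centre forms as a mixture that the next step erases.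

Step 11
Reactants: 20 tertiary benzylic carbinol (C-b epimers)
Product: 24 hepta-O-benzyl ether of 25 with free 4-OH on the benzofuran ring, via aryl trifluoroacetate carbinol 21 (not isolated), via benzylidene-indane trifluoroacetate 22 (not isolated), via cyclised trifluoroacetate 23 (not isolated)
Conditions: (CF3CO)2O (4 equiv), 2,6-lutidine (2 equiv), CH2Cl2, 0 °C, 30 min; then CF3CO2H (20 equiv), 0 °C → rt; then MeOH/aq NaHCO3
Reagents that add atoms: none
Why: TFAA/lutidine first masks the benzofuran C4 phenol as its trifluoroacetate (21); TFA then ionises the tertiary carbinol, loss of a benzylic proton gives the E/Z benzylidene-indane 22, and reprotonation at C-b gives the para-benzyloxybenzyl cation at C-c, which is captured by benzofuran C5 (23). The closest known reaction type is the acid-mediated dehydrative Friedel–Crafts cyclisation of 1-benzylindan-1-ols or 1-benzylidene-2-arylindanes to tetrahydroindeno[2,1-a]indenes. The cyclopentane closes by electrophilic aromatic substitution in which the cationic carbon and both arene carbons (C5 and C6) lie in the new five-membered ring (endo with respect to the arene π-bond). C-b is set by protonation anti to the neighbouring benzofuranyl group on C-d, and only the resulting cis cation can reach the arene while the trans cation reverts to the alkene, so both carbinol epimers and both alkene isomers should converge on the cis ring fusion. C-c is set in the C–C bond formation with its aryl group on the convex face, away from the resorcinol ring. The step needs attack at C5 and not at C7: C5 is para to the dihydrofuran oxygen, whereas the C4 oxygen, which would direct para to C7, is switched off as the trifluoroacetate, and this ester is removed by the methanolic bicarbonate work-up.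

Step 12
Reactants: 24 hepta-O-benzyl ether
Product: 25 CNP0198336.1
Conditions: H2 (1 atm), 10% Pd/C, EtOAc/MeOH, rt
Reagents that add atoms: none
Why: Hydrogenolysis of the seven benzyl aryl ethers under neutral conditions; no stereocentre is involved and the cyclic benzylic ether of the dihydrofuran should cleave much more slowly than the O-benzyl groups.

**Compound list**

1 | 1-[3,5-bis(benzyloxy)phenyl]ethanone | CC(=O)c1cc(OCc2ccccc2)cc(OCc2ccccc2)c1 | starting material
2 | 1-[3,5-bis(benzyloxy)-2-bromophenyl]ethanone | CC(=O)c1cc(OCc2ccccc2)cc(OCc2ccccc2)c1Br | intermediate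
3 | 4-(benzyloxy)benzaldehyde | O=Cc1ccc(OCc2ccccc2)cc1 | starting material
4 | (E)-1-[3,5-bis(benzyloxy)-2-bromophenyl]-3-[4-(benzyloxy)phenyl]prop-2-en-1-one | O=C(/C=C/c1ccc(OCc2ccccc2)cc1)c1cc(OCc2ccccc2)cc(OCc2ccccc2)c1Br | intermediate
5 | (R)-4,6-bis(benzyloxy)-3-[4-(benzyloxy)phenyl]indan-1-one | c1ccccc1COc1ccc([C@@H]2c3c(OCc4ccccc4)cc(OCc4ccccc4)cc3C(=O)C2)cc1 | intermediate
6 | 1,3-bis(benzyloxy)-5-bromobenzene | Brc1cc(OCc2ccccc2)cc(OCc2ccccc2)c1 | starting material
7 | 4-bromo-2,6-difluorobenzoyl chloride | O=C(Cl)c1c(F)cc(Br)cc1F | starting material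
8 | [3,5-bis(benzyloxy)phenyl]magnesium bromide | Br[Mg]c1cc(OCc2ccccc2)cc(OCc2ccccc2)c1 | intermediate
9 | [3,5-bis(benzyloxy)phenyl](4-bromo-2,6-difluorophenyl)methanone | O=C(c1cc(OCc2ccccc2)cc(OCc2ccccc2)c1)c1c(F)cc(Br)cc1F | intermediate
10 | [4-(benzyloxy)phenyl]methanol | OCc1ccc(OCc2ccccc2)cc1 | starting material
11 | [3,5-bis(benzyloxy)phenyl](4-bromo-2,6-bis{[4-(benzyloxy)benzyl]oxy}phenyl)methanone | O=C(c1cc(OCc2ccccc2)cc(OCc2ccccc2)c1)c1c(OCc2ccc(OCc3ccccc3)cc2)cc(Br)cc1OCc1ccc(OCc2ccccc2)cc1 | intermediate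
12 | hydrazone of ketone 11 | NN=C(c1cc(OCc2ccccc2)cc(OCc2ccccc2)c1)c1c(OCc2ccc(OCc3ccccc3)cc2)cc(Br)cc1OCc1ccc(OCc2ccccc2)cc1 | intermediate
13 | diaryldiazomethane from 12 | [N-]=[N+]=C(c1cc(OCc2ccccc2)cc(OCc2ccccc2)c1)c1c(OCc2ccc(OCc3ccccc3)cc2)cc(Br)cc1OCc1ccc(OCc2ccccc2)cc1 | intermediate
14 | (2R,3S)-cis-2-[4-(benzyloxy)phenyl]-3-[3,5-bis(benzyloxy)phenyl]-4-{[4-(benzyloxy)benzyl]oxy}-6-bromo-2,3-dihydrobenzofuran | Brc1cc(OCc3ccc(OCc4ccccc4)cc3)c2[C@H](c3cc(OCc4ccccc4)cc(OCc4ccccc4)c3)[C@H](c3ccc(OCc4ccccc4)cc3)Oc2c1 | intermediate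
15 | (2R,3R)-trans-2,3-diarylindan-1-one carrying the (2R,3S)-cis-dihydrobenzofuran-6-yl group of 14 at C2 | c1ccccc1COc1ccc([C@@H]2c3c(OCc4ccccc4)cc(OCc4ccccc4)cc3C(=O)[C@H]2c2cc(OCc3ccc(OCc4ccccc4)cc3)c3[C@H](c4cc(OCc5ccccc5)cc(OCc5ccccc5)c4)[C@H](c4ccc(OCc5ccccc5)cc4)Oc3c2)cc1 | intermediate
16 | phenol of 15 with the benzofuran ring still (2R,3S)-cis | c1ccccc1COc1ccc([C@@H]2c3c(OCc4ccccc4)cc(OCc4ccccc4)cc3C(=O)[C@H]2c2cc(O)c3[C@H](c4cc(OCc5ccccc5)cc(OCc5ccccc5)c4)[C@H](c4ccc(OCc5ccccc5)cc4)Oc3c2)cc1 | intermediate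
17 | (2R,3R)-trans-2,3-diarylindan-1-one with (2S,3S)-trans-4-hydroxy-2,3-dihydrobenzofuran-6-yl group | c1ccccc1COc1ccc([C@@H]2c3c(OCc4ccccc4)cc(OCc4ccccc4)cc3C(=O)[C@H]2c2cc(O)c3[C@H](c4cc(OCc5ccccc5)cc(OCc5ccccc5)c4)[C@@H](c4ccc(OCc5ccccc5)cc4)Oc3c2)cc1 | intermediate
18 | 1-(benzyloxy)-4-(chloromethyl)benzene | ClCc1ccc(OCc2ccccc2)cc1 | starting material
19 | [4-(benzyloxy)benzyl]magnesium chloride | Cl[Mg]Cc1ccc(OCc2ccccc2)cc1 | intermediate
20 | (2R,3R)-1-[4-(benzyloxy)benzyl]indan-1-ol from 17 (both C1 epimers; benzofuran 2S,3S) | c1ccccc1COc1ccc([C@@H]2c3c(OCc4ccccc4)cc(OCc4ccccc4)cc3C(O)(Cc3ccc(OCc4ccccc4)cc3)[C@H]2c2cc(O)c3[C@H](c4cc(OCc5ccccc5)cc(OCc5ccccc5)c4)[C@@H](c4ccc(OCc5ccccc5)cc4)Oc3c2)cc1 | intermediate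
21 | aryl trifluoroacetate of 20 | c1ccccc1COc1ccc([C@@H]2c3c(OCc4ccccc4)cc(OCc4ccccc4)cc3C(O)(Cc3ccc(OCc4ccccc4)cc3)[C@H]2c2cc(OC(=O)C(F)(F)F)c3[C@H](c4cc(OCc5ccccc5)cc(OCc5ccccc5)c4)[C@@H](c4ccc(OCc5ccccc5)cc4)Oc3c2)cc1 | intermediate
22 | 1-[4-(benzyloxy)benzylidene]indane aryl trifluoroacetate (E/Z mixture) | c1ccccc1COc1ccc([C@@H]2c3c(OCc4ccccc4)cc(OCc4ccccc4)cc3C(=Cc3ccc(OCc4ccccc4)cc3)[C@H]2c2cc(OC(=O)C(F)(F)F)c3[C@H](c4cc(OCc5ccccc5)cc(OCc5ccccc5)c4)[C@@H](c4ccc(OCc5ccccc5)cc4)Oc3c2)cc1 | intermediate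
23 | cyclised pentacycle as aryl trifluoroacetate (stereocentres as in 25) | c1ccccc1COc1ccc([C@@H]2c3c(OCc4ccccc4)cc(OCc4ccccc4)cc3[C@H]3[C@H](c4ccc(OCc5ccccc5)cc4)c4c(cc5c(c4OC(=O)C(F)(F)F)[C@H](c4cc(OCc6ccccc6)cc(OCc6ccccc6)c4)[C@@H](c4ccc(OCc6ccccc6)cc4)O5)[C@@H]23)cc1 | intermediate
24 | hepta-O-benzyl ether of 25 with free 4-OH on the benzofuran ring (four core methines R; dihydrofuran 2S,3S) | c1ccccc1COc1ccc([C@@H]2c3c(OCc4ccccc4)cc(OCc4ccccc4)cc3[C@H]3[C@H](c4ccc(OCc5ccccc5)cc4)c4c(cc5c(c4O)[C@H](c4cc(OCc6ccccc6)cc(OCc6ccccc6)c4)[C@@H](c4ccc(OCc6ccccc6)cc4)O5)[C@@H]23)cc1 | intermediate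
25 | CNP0198336.1 (cis-fused dibenzobicyclo[3.3.0]octane with both 4-hydroxyphenyl groups exo; four core methines R; trans-dihydrofuran 2S,3S) | Oc1ccc([C@@H]2c3c(O)cc(O)cc3[C@H]3[C@H](c4ccc(O)cc4)c4c(cc5c(c4O)[C@H](c4cc(O)cc(O)c4)[C@@H](c4ccc(O)cc4)O5)[C@@H]23)cc1 | target

**Totals.** 12 steps in all; longest linear sequence 9 steps (steps 4–12).

**Steps most likely to fail**

Step 11. The closure may leak to C7 if the trifluoroacetate mask is incomplete or its directing bias is too small, and the exocyclic double bond may migrate into the indane ring before the cation is trapped. Fallback with a physical blocking group: from 17, tetrabutylammonium tribromide (1 equiv, CH2Cl2/MeOH, −20 °C) should brominate para to the free phenol and give the C7-bromo phenol ketone F1. Addition of 19/CeCl3 as in step 10 gives the C7-bromo carbinol F2. Catalytic TsOH in HFIP/CH2Cl2 at 0 °C can then close only at C5 and gives the C7-bromo pentacycle F3. H2, Pd/C and Et3N remove the bromine together with the benzyl groups, and the route is rejoined at 25.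

Step 7. The doubly ortho-substituted diaryl carbene may give weak enantio-induction with the chiral Rh catalyst, or dimerise to the azine. Fallback by resolution through the enantiopure coupling partner: from 12, MnO2 and then achiral Rh2(esp)2 give racemic cis material, i.e. 14 together with its (2S,3R)-enantiomer F4. Coupling with 5 under the conditions of step 8 gives 15 and its benzofuran-epimeric diastereomer F5. The conditions of step 9 give 17 and the diastereomeric phenol F6, which are separated by chromatography, and the route is rejoined at 17.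

Step 3. Hydrodebromination and low enantioselectivity are possible with the doubly ortho-substituted aryl bromide. Fallback through a different metal and mechanism: from 4, Miyaura borylation (B2pin2, Pd(dppf)Cl2, KOAc, dioxane, 80 °C) gives the arylboronate chalcone F7. Rh(I)-catalysed asymmetric intramolecular 1,4-addition ([Rh(C2H4)2Cl]2, chiral phosphoramidite or diene ligand, aq K3PO4, toluene) then closes the indanone and returns to the route at 5.

**Further compounds**

F1 | step 11 | C7-bromo derivative of phenol ketone 17 | c1ccccc1COc1ccc([C@@H]2c3c(OCc4ccccc4)cc(OCc4ccccc4)cc3C(=O)[C@H]2c2cc(O)c3[C@H](c4cc(OCc5ccccc5)cc(OCc5ccccc5)c4)[C@@H](c4ccc(OCc5ccccc5)cc4)Oc3c2Br)cc1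
F2 | step 11 | C7-bromo derivative of carbinol 20 (both C1 epimers) | c1ccccc1COc1ccc([C@@H]2c3c(OCc4ccccc4)cc(OCc4ccccc4)cc3C(O)(Cc3ccc(OCc4ccccc4)cc3)[C@H]2c2cc(O)c3[C@H](c4cc(OCc5ccccc5)cc(OCc5ccccc5)c4)[C@@H](c4ccc(OCc5ccccc5)cc4)Oc3c2Br)cc1
F3 | step 11 | C7-bromo derivative of pentacycle 24 | c1ccccc1COc1ccc([C@@H]2c3c(OCc4ccccc4)cc(OCc4ccccc4)cc3[C@H]3[C@H](c4ccc(OCc5ccccc5)cc4)c4c(c(Br)c5c(c4O)[C@H](c4cc(OCc6ccccc6)cc(OCc6ccccc6)c4)[C@@H](c4ccc(OCc6ccccc6)cc4)O5)[C@@H]23)cc1
F4 | step 7 | (2S,3R)-enantiomer of 14 | Brc1cc(OCc3ccc(OCc4ccccc4)cc3)c2[C@@H](c3cc(OCc4ccccc4)cc(OCc4ccccc4)c3)[C@@H](c3ccc(OCc4ccccc4)cc3)Oc2c1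
F5 | step 7 | diastereomer of 15 with (2S,3R)-cis-dihydrobenzofuran | c1ccccc1COc1ccc([C@@H]2c3c(OCc4ccccc4)cc(OCc4ccccc4)cc3C(=O)[C@H]2c2cc(OCc3ccc(OCc4ccccc4)cc3)c3[C@@H](c4cc(OCc5ccccc5)cc(OCc5ccccc5)c4)[C@@H](c4ccc(OCc5ccccc5)cc4)Oc3c2)cc1
F6 | step 7 | diastereomer of 17 with (2R,3R)-trans-dihydrobenzofuran | c1ccccc1COc1ccc([C@@H]2c3c(OCc4ccccc4)cc(OCc4ccccc4)cc3C(=O)[C@H]2c2cc(O)c3[C@@H](c4cc(OCc5ccccc5)cc(OCc5ccccc5)c4)[C@H](c4ccc(OCc5ccccc5)cc4)Oc3c2)cc1
F7 | step 3 | (E)-1-[3,5-bis(benzyloxy)-2-(4,4,5,5-tetramethyl-1,3,2-dioxaborolan-2-yl)phenyl]-3-[4-(benzyloxy)phenyl]prop-2-en-1-one | O=C(/C=C/c1ccc(OCc2ccccc2)cc1)c1cc(OCc2ccccc2)cc(OCc2ccccc2)c1B1OC(C)(C)C(C)(C)O1
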